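## Structural features

25 is a 5,7-dimethoxyphthalide (2-benzofuran-1(3H)-one). Its C3 carries a six-methylene tether that ends at C2' of a 1,6-dioxaspiro[4.4]nonane (ring A: O1', C2'–C5'; ring B: C5', O6', C7'–C9'), with a methyl group on C7'. There are four stereocentres, all S: C3, C2', C5' and C7'. C2' and C5' are 1,3-related across O1' in ring A, and C5' and C7' are 1,3-related across O6' in ring B. C3 is insulated from this triad by six CH2 groups, so it must be set by a reagent or an auxiliary, and a wrong C3 epimer would be very hard to remove. The fragile points are the spiroketal (C5' epimerises under mild acid), the benzylic lactone C3–O bond on an electron-rich ring (ionisation, hydrogenolysis) and the lactone toward hydroxide. The real difficulty is C5': in 25 the C2' chain is cis to O6' and the C7' methyl is cis to O1', and a [5,5]-spiroketal offers no dependable thermodynamic preference for this arrangement. The key step uses the ring pattern: oxygen on C5 and C7, the carboxyl carbon C1 on C7a and the carbinol carbon C3 on C3a. This is the orsellinate pattern of a linear tetraketide folded by an aldol bond between C3a and C7a, so the six ring carbons, C1 and C3 can be laid out as one poly-β-carbonyl chain with its carboxyl end masked as a dioxinone.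

## Logic of the disconnections

25 to 24: the two aryl O–CH3 bonds at C5 and C7 are cut. The ring-forming chemistry delivers phenols, so the ethers are added last and the two oxygens never need to be told apart. The forward step must methylate the hydrogen-bonded C7 hydroxyl as well, with a base too weak to open the lactone or touch C3, and without acid.

24 to 22: the lactone bond O2–C1 is cut and the C3 oxygen is placed under silicon. In 22, C1 is already an activated aryl ester inside the dioxinone, so lactone closure, carboxyl activation and phenol masking are held in one heterocycle. The forward step must use fluoride only and close 5-exo-trig at C1 with retention at C3.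

22 to 20: the C3a–C7a bond is cut and the benzene ring is opened (formal rehydration). The whole arene becomes the chain C1–C7a–C7–C6–C5–C4–C3a–C3, in which only C3 is stereogenic. The forward step needs a six-membered aldol of the dioxinone α-carbon on the C3a ketone, dehydration, and no enolisation toward C3. 20 and 22 map atom for atom and descriptor for descriptor onto 25.

20 to 19 and 17: the C4–C3a bond is cut. This separates the achiral tricarbonyl head from the chiral lipophilic part at a carbonyl group and makes the route convergent. The dianion of 19 must react at its terminal carbon with a hindered α-silyloxy acyl donor without proton transfer at C3. For this reason 17 is an N-methoxy-N-methylamide, whose chelated adduct keeps the new ketone masked until the quench.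

19 to 18: the C5–C6 bond is cut (acetyl carbon to the dioxinone methyl carbon). One acylation of a commercial compound is required, at carbon and not at oxygen.

17 to 16 to 15 to 14: the O–Si bond, the C3a–N bond (amide exchange) and the C3–O bond are cut in turn. Because C3 is isolated, the stereo-controlling element is placed next to it, which reduces C3 to an enolate oxidation with separable diastereomers. The forward steps need face-selective hydroxylation and removal of the auxiliary without touching C3 or the ketal.

14 to 11 and 12, and 11 to 10 to 8: the N–C3a acyl bond is cut and C3a is taken down in oxidation level. C3a and C3 are the two alkene carbons of 8, so no carbon is removed and put back. The forward steps are anti-Markovnikov hydration and oxidation at basic or near-neutral pH.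

8 to 6: the C5'–O1' and C5'–O6' bonds are cut. Rings A and B and the C5' centre disappear and an open chain with only C2' and C7' remains. The price is that C5' is set by equilibrium, so the (5S) epimer must be separated, the other recycled, and all later steps kept free of acid.

6 to 3, 4 and 2: the C3'–C4' and C8'–C9' bonds are cut. 3 serves as an α,α'-dianion equivalent of acetone, and both carbinol centres arrive ready-made in 4 and 2. The forward step needs two ordered metalations and epoxide opening at the terminal carbon.

2 to 1: no bond is cut; the enantiomer is selected by kinetic resolution, which fixes C2' at the outset.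

## Other disconnections considered

Alternative 1: The cut is made late in the spiroketal, at O6'–C5' and O1'–C2'. In the forward sense PdCl2(MeCN)2, a salt of divalent palladium, acts on the hydroxy keto E-allylic alcohol A2. The C7' hydroxyl adds reversibly to the C5' carbonyl, and the hemiketal hydroxyl attacks C2' with allylic transposition and syn loss of the allylic hydroxyl. This closes rings B and A and gives the alkenyl spiroketal A1; hydrogenation of the side-chain alkene would finish.
- In favour: two rings form in one near-neutral operation, and C2' is set by 1,3-chirality transfer from a carbinol that reagent-controlled reductions make reliably.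
- Better than the chosen plan: the spiroketal is formed last and sees only one further step, so C5' is less exposed to later chemistry.
- Equal to the chosen plan: chirality transfer fixes C2' only. C5' comes from whichever hemiketal anomer closes and can still equilibrate under the Lewis-acidic metal salt.
- Against: it needs a sacrificial stereocentre, and the final hydrogenation must spare the benzylic lactone C3–O bond.
- Comparison: structurally it leaves the arene, the lactone and C3 to be solved separately. Mechanistically it is a metal-templated SN2' process in place of a base-mediated condensation. No saving in steps is expected, because A2 itself carries a ketone, two carbinols and a defined alkene.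

Alternative 2: The cuts are C3–C3a and C7a–C1, so the arene is bought. Forward, carbamate A4 is lithiated next to oxygen in the presence of a sparteine-type diamine. The configurationally defined carbanion adds to the aryne A6, released from ortho-lithiated A5, at the future C3a. The aryllithium formed at C7a, ortho to methoxyl, then captures the carbamoyl group from the neighbouring oxygen to give the hydroxy amide A3, which would be lactonised.
- In favour: both methyl ethers and the benzene ring come ready-made, C3 is set under reagent control in the step that makes both ring–carbon bonds, and the methoxyl group polarises the aryne in the required sense.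
- Better than the chosen plan: from 8 only about four operations would be needed, so step economy is clearly better.
- Against: the two organolithium species have conflicting temperature windows (the lithiated carbamate is configurationally stable only cold; fluoride loss from the lithiated arene needs warming). The aryne can be captured by its own precursor, and the steric course at C3 is uncertain. The enantiomeric ratio would be high but not complete, and the minor C3 epimer would be inseparable. Lactonisation of the hindered tertiary amide normally calls for acid and heat, which endangers C5' and the benzylic C3–O bond.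
- Comparison: the chosen plan is better on purity at C3 and on mildness after the key step; on convergence it is not.

Alternative 3: The cut is O6'–C5' only, with ring A kept as the 4',5'-enol ether A8. Forward, dimethyldioxirane epoxidises A8 on the face away from the C2' chain to give oxirane A9. In methanol the C7' hydroxyl opens it at C5' with inversion, closing ring B and giving the 4'-hydroxy spiroketal A7. Removal of the extra hydroxyl (thiocarbonyl derivative, tin hydride) would follow.
- Better than the chosen plan: this is the only one of the four plans in which C5' is set by a stereospecific, kinetically controlled event and not by an equilibrium. The required C5' configuration is not expected to be the favoured one, so this is a real advantage.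
- Against: A8 is an acid-sensitive 5-alkyl-2,3-dihydrofuran that must be made with the phthalide chain attached, and the facial bias rests on one substituent across O1' in a nearly flat ring. The 4'-hydroxyl is foreign to 25 and costs two further steps, so after its key step it is longer (three steps against two).
- Equal to the chosen plan: once ring B is closed the product is as vulnerable to acid as any intermediate of the chosen plan.
- Comparison: structurally it solves the spiroketal but not the arene or C3. Mechanistically it trades a thermodynamic ketalisation for an oxidation and an SN2-type opening.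

Key step: step 12

Assumption: the two C5' epimers of the [5,5]-spiroketal are taken to be close in energy and to interconvert only under acid, so 8 is secured by separation and recycling in step 3 and stays configurationally stable in the acid-free steps that follow.

Locants C1–C7a refer to the phthalide of 25 and C2'–C9' to its spiroketal. In the names below, "Sk" stands for (2S,5S,7S)-7-methyl-1,6-dioxaspiro[4.4]nonan-2-yl.

## Route

Step 1
Reactants: 1 rac-2-(oct-7-en-1-yl)oxirane (1,2-epoxydec-9-ene)
Product: 2 (S)-2-(oct-7-en-1-yl)oxirane
Conditions: (S,S)-(salen)Co(OAc) 0.5 mol % (acetate of trivalent cobalt; salen = N,N'-bis(3,5-di-tert-butylsalicylidene)cyclohexane-1,2-diamine dianion), H2O 0.55 equiv, a little THF, 0 °C to rt; distillation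
Reagents that add atoms: none
Why: Jacobsen hydrolytic kinetic resolution: the chiral cobalt–salen Lewis acid hydrates the (R)-oxirane much faster, so with slightly more than half an equivalent of water the volatile (S)-oxirane should be recovered in high enantiomeric purity; this fixes the future C2' and leaves the alkene untouched.

Step 2
Reactants: 3 acetone N,N-dimethylhydrazone; 4 (S)-2-methyloxirane; 2 (S)-2-(oct-7-en-1-yl)oxirane
Product: 6 (2S,8S)-5-(2,2-dimethylhydrazinylidene)hexadec-15-ene-2,8-diol, via monoalkylated hydrazone alkoxide 5 (not isolated)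
Conditions: n-BuLi 1.05 equiv, THF, −78 to 0 °C; 4, −78 °C to rt; n-BuLi 1.1 equiv, −78 to 0 °C; 2, 0 °C to rt; H2O
Reagents that add atoms: none
Why: Twofold Corey–Enders azaenolate alkylation in one flask: the lithiated hydrazone opens each oxirane at its CH2 terminus (SN2), and the second lithiation occurs at the remaining methyl group because hydrazone azaenolates form at the less substituted α-carbon. C7' and C2' are carried over unchanged from 4 and 2, since no bond to either carbinol carbon is made or broken.

Step 3
Reactants: 6 (2S,8S)-5-(2,2-dimethylhydrazinylidene)hexadec-15-ene-2,8-diol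
Product: 8 (2S,5S,7S)-2-methyl-7-(oct-7-en-1-yl)-1,6-dioxaspiro[4.4]nonane, via dihydroxy ketone 7 (not isolated)
Conditions: 1 M aq HCl, THF, 0 °C to rt; NaHCO3 work-up; chromatography on Et3N-washed SiO2; the unwanted C5' epimer re-equilibrated (PPTS cat., CH2Cl2) and separated again
Reagents that add atoms: none
Why: Acid hydrolysis of the hydrazone releases ketone 7, which closes twice to the [5,5]-spiroketal (thermodynamic ketalisation). C2' and C7' are fixed, but C5' is set only by equilibrium, so both epimers are expected; the (5S) epimer is taken by chromatography and the other is returned to the equilibrium.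

Step 4
Reactants: 8 (2S,5S,7S)-2-methyl-7-(oct-7-en-1-yl)-1,6-dioxaspiro[4.4]nonane
Product: 10 8-(Sk)octan-1-ol, via B-alkyl-9-borabicyclononane 9 (not isolated)
Conditions: 9-BBN-H 1.3 equiv, THF, 0 °C to rt; then 3 M aq NaOH, 30% H2O2, 0 °C to rt
Reagents that add atoms: hydrogen peroxide, OO
Why: Brown hydroboration–oxidation: the bulky borane places boron on the terminal carbon and alkaline peroxide replaces it by hydroxyl; the medium is basic throughout, so the ketal is not at risk.

Step 5
Reactants: 10 8-(Sk)octan-1-ol
Product: 11 8-(Sk)octanoic acid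
Conditions: TEMPO 10 mol %, NaClO2 2 equiv, NaOCl 2 mol %, MeCN–phosphate buffer pH 6.7, 35 °C; Na2SO3; extraction at about pH 5; used directly
Reagents that add atoms: sodium chlorite, [Na+].[O-]Cl=O
Why: Nitroxyl-catalysed oxidation of a primary alcohol to the carboxylic acid with chlorite as terminal oxidant; it runs near neutral pH, which avoids the acid that would scramble C5'.

Step 6
Reactants: 11 8-(Sk)octanoic acid; 12 (S)-4-benzyl-1,3-oxazolidin-2-one
Product: 14 (S)-4-benzyl-3-[8-(Sk)octanoyl]-1,3-oxazolidin-2-one, via mixed pivalic anhydride 13 (not isolated)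
Conditions: t-BuCOCl 1.1 equiv, Et3N 2.5 equiv, THF, −20 °C; then LiCl 1.1 equiv, 12, −20 °C to rt
Reagents that add atoms: none
Why: N-acylation of the oxazolidinone through a mixed anhydride with LiCl activation; the nucleophile attacks the less hindered carbonyl of 13.

Step 7
Reactants: 14 (S)-4-benzyl-3-[8-(Sk)octanoyl]-1,3-oxazolidin-2-one
Product: 15 (S)-4-benzyl-3-[(2S)-2-hydroxy-8-(Sk)octanoyl]-1,3-oxazolidin-2-one
Conditions: NaN(SiMe3)2 1.1 equiv, THF, −78 °C; 2-(phenylsulfonyl)-3-phenyloxaziridine 1.3 equiv, −78 °C; AcOH quench at −78 °C; chromatography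
Reagents that add atoms: 2-(phenylsulfonyl)-3-phenyloxaziridine, O=S(=O)(c1ccccc1)N1OC1c1ccccc1
Why: Evans asymmetric enolate hydroxylation: the chelated Z-sodium enolate is oxidised by the N-sulfonyloxaziridine on the face opposite the benzyl group, which with the (S)-auxiliary should give the (2S)-alcohol, the future C3. The minor epimer is a diastereomer right next to the auxiliary and can be removed by chromatography.

Step 8
Reactants: 15 (S)-4-benzyl-3-[(2S)-2-hydroxy-8-(Sk)octanoyl]-1,3-oxazolidin-2-one
Product: 16 (2S)-2-hydroxy-N-methoxy-N-methyl-8-(Sk)octanamide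
Conditions: MeNHOMe·HCl 3 equiv, AlMe3 3 equiv, THF–CH2Cl2, −10 to 0 °C; aq potassium sodium tartrate
Reagents that add atoms: N,O-dimethylhydroxylamine hydrochloride, CNOC.Cl
Why: Weinreb transamidation of the imide by an aluminium amide: the aluminium alkoxide of the free α-hydroxyl directs attack to the exocyclic carbonyl, the auxiliary is recovered and C3 is not touched. The donor solvent and low temperature keep the aluminium species from acting on the ketal.

Step 9
Reactants: 16 (2S)-2-hydroxy-N-methoxy-N-methyl-8-(Sk)octanamide
Product: 17 (2S)-2-[(tert-butyldimethylsilyl)oxy]-N-methoxy-N-methyl-8-(Sk)octanamide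
Conditions: t-BuMe2SiCl 1.5 equiv, imidazole 3 equiv, DMF, rt
Reagents that add atoms: tert-butyl(chloro)dimethylsilane, C[Si](C)(Cl)C(C)(C)C
Why: Silyl ether formation on the secondary alcohol under imidazole catalysis; the silyl group will stop the C3 oxygen from adding to the β-carbonyl in 20 and is the trigger for the later lactonisation.

Step 10
Reactants: 18 2,2,6-trimethyl-4H-1,3-dioxin-4-one
Product: 19 2,2-dimethyl-6-(2-oxopropyl)-4H-1,3-dioxin-4-one
Conditions: 18 2 equiv, LiN(SiMe3)2 2 equiv, THF, −78 °C; AcCl 1 equiv, −78 to −30 °C; aq NH4Cl
Reagents that add atoms: acetyl chloride, CC(=O)Cl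
Why: Vinylogous Claisen acylation: the amide base removes a proton from the C6 methyl group of 18 and the dienolate is acylated at that γ-carbon; the second equivalent of enolate absorbs the more acidic product.

Step 11
Reactants: 19 2,2-dimethyl-6-(2-oxopropyl)-4H-1,3-dioxin-4-one; 17 (2S)-2-[(tert-butyldimethylsilyl)oxy]-N-methoxy-N-methyl-8-(Sk)octanamide
Product: 20 6-[(5S)-5-[(tert-butyldimethylsilyl)oxy]-2,4-dioxo-11-(Sk)undecyl]-2,2-dimethyl-4H-1,3-dioxin-4-one
Conditions: 19 2 equiv, LiN(iPr)2 4.2 equiv, THF, −78 °C; 17 1 equiv, −78 to −40 °C; aq NH4Cl at −78 °C; used with minimal purification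
Reagents that add atoms: none
Why: Crossed Claisen condensation of a 1,3-dicarbonyl dianion: the more reactive terminal carbanion of the dianion of 19 adds to the N-methoxy-N-methylamide, and the chelated tetrahedral adduct keeps the new ketone masked until the quench, which prevents a second addition and enolisation at the silyloxy carbon. No stereocentre is formed; C3 is carried over.

Step 12
Reactants: 20 6-[(5S)-5-[(tert-butyldimethylsilyl)oxy]-2,4-dioxo-11-(Sk)undecyl]-2,2-dimethyl-4H-1,3-dioxin-4-one
Product: 22 5-[(1S)-1-[(tert-butyldimethylsilyl)oxy]-7-(Sk)heptyl]-7-hydroxy-2,2-dimethyl-4H-1,3-benzodioxin-4-one, via cyclic aldol carbinol 21 (not isolated)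
Conditions: Et3N 3 equiv, CH2Cl2, rt
Reagents that add atoms: none
Why: Et3N removes a proton from the doubly activated methylene/1,3-diketone region of 20, and the extended enolate is nucleophilic at the dioxinone α-carbon (future C7a). This carbon adds to the ketone next to the silyloxy carbon (future C3a) in a 6-(enolexo)-exo-trig aldol closure to give carbinol 21; E1cB loss of water and tautomerisation of the dienone then give the phenol, so the C3a–C7a bond and the benzene ring are made in one operation. The closest known reaction type is the amine- or carbonate-mediated aldol aromatisation of 6-(2,4-dioxoalkyl)dioxinones to acetonide-masked resorcylates, the laboratory counterpart of orsellinate-type polyketide cyclisation. No stereocentre is created: the carbinol carbon of 21 becomes aromatic and C3 is only carried through. Site selectivity is secured by ring size, because the dioxinone α-carbon can reach only the terminal ketone through a six-membered transition state (the nearer ketone would give a four-membered ring); the dioxinone carbonyl is a poor electrophile at room temperature, so Claisen-type C-acylation and ketene-derived pyranone formation, which need heat, should not compete. Integrity of C3 is secured because the C3a ketone enolises toward C4, which lies between two carbonyls, and not toward the tertiary silyloxy carbon; after aromatisation C3–H is merely benzylic. The silyl ether keeps the C3 oxygen from adding to the C5 carbonyl or to C1 before the ring exists, and the ketal is inert to a tertiary amine.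

Step 13
Reactants: 22 5-[(1S)-1-[(tert-butyldimethylsilyl)oxy]-7-(Sk)heptyl]-7-hydroxy-2,2-dimethyl-4H-1,3-benzodioxin-4-one
Product: 24 (3S)-5,7-dihydroxy-3-[6-(Sk)hexyl]-2-benzofuran-1(3H)-one, via desilylated benzylic alkoxide 23 (not isolated)
Conditions: Bu4NF 2.5 equiv, THF, 0 °C to rt; aq NH4Cl
Reagents that add atoms: none
Why: Fluoride desilylation followed by intramolecular transesterification: the benzylic alkoxide attacks the dioxinone carbonyl (5-exo-trig) and the expelled hemiketal alkoxide loses acetone, which makes the step irreversible and frees the C7 phenol. The C3–O bond is never broken, so C3 is retained.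

Step 14
Reactants: 24 (3S)-5,7-dihydroxy-3-[6-(Sk)hexyl]-2-benzofuran-1(3H)-one
Product: 25 (3S)-5,7-dimethoxy-3-[6-(Sk)hexyl]-2-benzofuran-1(3H)-one
Conditions: MeI 5 equiv, K2CO3 4 equiv, acetone, reflux
Reagents that add atoms: iodomethane, CI
Why: Williamson O-methylation of both phenols with a weak base; the C7 hydroxyl, hydrogen-bonded to the lactone carbonyl, needs the excess reagent and warming, and carbonate is too weak to deprotonate C3 or to affect the ketal.

## Compound list

1 | rac-2-(oct-7-en-1-yl)oxirane | C=CCCCCCCC1CO1 | starting material
2 | (S)-2-(oct-7-en-1-yl)oxirane | C=CCCCCCC[C@H]1CO1 | intermediate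
3 | acetone N,N-dimethylhydrazone | CC(C)=NN(C)C | starting material
4 | (S)-2-methyloxirane | C[C@H]1CO1 | starting material
5 | (S)-5-(2,2-dimethylhydrazinylidene)hexan-2-ol (lithium alkoxide in the flask) | CC(=NN(C)C)CC[C@H](C)O | intermediate
6 | (2S,8S)-5-(2,2-dimethylhydrazinylidene)hexadec-15-ene-2,8-diol | C=CCCCCCC[C@H](O)CCC(=NN(C)C)CC[C@H](C)O | intermediate
7 | (2S,8S)-2,8-dihydroxyhexadec-15-en-5-one | C=CCCCCCC[C@H](O)CCC(=O)CC[C@H](C)O | intermediate
8 | (2S,5S,7S)-2-methyl-7-(oct-7-en-1-yl)-1,6-dioxaspiro[4.4]nonane | C=CCCCCCC[C@H]1CC[C@]2(CC[C@H](C)O2)O1 | intermediate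
9 | 9-[8-(Sk)octyl]-9-borabicyclo[3.3.1]nonane | B1(CCCCCCCC[C@H]2CC[C@]3(CC[C@H](C)O3)O2)C2CCCC1CCC2 | intermediate
10 | 8-(Sk)octan-1-ol | OCCCCCCCC[C@H]1CC[C@]2(CC[C@H](C)O2)O1 | intermediate
11 | 8-(Sk)octanoic acid | OC(=O)CCCCCCC[C@H]1CC[C@]2(CC[C@H](C)O2)O1 | intermediate
12 | (S)-4-benzyl-1,3-oxazolidin-2-one | O=C1N[C@@H](Cc2ccccc2)CO1 | starting material
13 | 8-(Sk)octanoic pivalic anhydride | CC(C)(C)C(=O)OC(=O)CCCCCCC[C@H]1CC[C@]2(CC[C@H](C)O2)O1 | intermediate
14 | (S)-4-benzyl-3-[8-(Sk)octanoyl]-1,3-oxazolidin-2-one | O=C(CCCCCCC[C@H]1CC[C@]2(CC[C@H](C)O2)O1)N1[C@@H](Cc2ccccc2)COC1=O | intermediate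
15 | (S)-4-benzyl-3-[(2S)-2-hydroxy-8-(Sk)octanoyl]-1,3-oxazolidin-2-one | O=C([C@@H](O)CCCCCC[C@H]1CC[C@]2(CC[C@H](C)O2)O1)N1[C@@H](Cc2ccccc2)COC1=O | intermediate
16 | (2S)-2-hydroxy-N-methoxy-N-methyl-8-(Sk)octanamide | CON(C)C(=O)[C@@H](O)CCCCCC[C@H]1CC[C@]2(CC[C@H](C)O2)O1 | intermediate
17 | (2S)-2-[(tert-butyldimethylsilyl)oxy]-N-methoxy-N-methyl-8-(Sk)octanamide | CON(C)C(=O)[C@@H](O[Si](C)(C)C(C)(C)C)CCCCCC[C@H]1CC[C@]2(CC[C@H](C)O2)O1 | intermediate
18 | 2,2,6-trimethyl-4H-1,3-dioxin-4-one | CC1=CC(=O)OC(C)(C)O1 | starting material
19 | 2,2-dimethyl-6-(2-oxopropyl)-4H-1,3-dioxin-4-one | CC(=O)CC1=CC(=O)OC(C)(C)O1 | intermediate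
20 | 6-[(5S)-5-[(tert-butyldimethylsilyl)oxy]-2,4-dioxo-11-(Sk)undecyl]-2,2-dimethyl-4H-1,3-dioxin-4-one | CC1(C)OC(=O)C=C(CC(=O)CC(=O)[C@H](CCCCCC[C@H]2CC[C@]3(CC[C@H](C)O3)O2)O[Si](C)(C)C(C)(C)C)O1 | intermediate
21 | 5-[(1S)-1-[(tert-butyldimethylsilyl)oxy]-7-(Sk)heptyl]-5-hydroxy-2,2-dimethyl-5,6-dihydro-4H-1,3-benzodioxine-4,7(8H)-dione (either configuration at the ring carbinol) | CC1(C)OC(=O)C2=C(O1)CC(=O)CC2(O)[C@H](CCCCCC[C@H]3CC[C@]4(CC[C@H](C)O4)O3)O[Si](C)(C)C(C)(C)C | intermediate
22 | 5-[(1S)-1-[(tert-butyldimethylsilyl)oxy]-7-(Sk)heptyl]-7-hydroxy-2,2-dimethyl-4H-1,3-benzodioxin-4-one | CC1(C)OC(=O)c2c(O1)cc(O)cc2[C@H](CCCCCC[C@H]3CC[C@]4(CC[C@H](C)O4)O3)O[Si](C)(C)C(C)(C)C | intermediate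
23 | 7-hydroxy-5-[(1S)-1-hydroxy-7-(Sk)heptyl]-2,2-dimethyl-4H-1,3-benzodioxin-4-one (alkoxide in the flask) | CC1(C)OC(=O)c2c(O1)cc(O)cc2[C@H](CCCCCC[C@H]3CC[C@]4(CC[C@H](C)O4)O3)O | intermediate
24 | (3S)-5,7-dihydroxy-3-[6-(Sk)hexyl]-2-benzofuran-1(3H)-one | Oc1cc(O)c2c(c1)[C@H](CCCCCC[C@H]1CC[C@]3(CC[C@H](C)O3)O1)OC2=O | intermediate
25 | (3S)-5,7-dimethoxy-3-[6-(Sk)hexyl]-2-benzofuran-1(3H)-one | COc1cc(OC)c2c(c1)[C@H](CCCCCC[C@H]1CC[C@]3(CC[C@H](C)O3)O1)OC2=O | target

## Step count and risks

Total: 14 steps. Longest linear sequence: 13 steps (steps 1–9 and 11–14); step 10 is a one-step branch.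

Key step, step 12. The most likely failure is slow carbon–carbon bond formation at the α-branched, silyloxy-bearing ketone. Slower processes could then take over: oxygen cyclisation of the enolised triketide to a pyranone, retro-Claisen cleavage, or gradual erosion at C3 on long exposure to base. The fallback sets out from 20 and changes the nucleophile. Heating 20 in toluene with methanol causes retro-hetero-Diels–Alder loss of acetone to the acylketene F1, which methanol captures as the methyl triketo ester F2. Its β-keto ester methylene is more acidic and conformationally freer than the dioxinone α-carbon. K2CO3 in methanol followed by acetic acid should close the same C3a–C7a bond and give the methyl resorcylate F3. Bu4NF then removes the silyl group and the alkoxide displaces methoxide, which returns the route at 24.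

Step 3. The risk is thermodynamic control at C5': the required (5S) arrangement may be the minor component of the equilibrium, and the two non-polar epimers may co-elute. The fallback sets out from 2 and replaces equilibrium by a stereospecific closure.
- Lithium acetylide–ethylenediamine complex in DMSO opens 2 to (S)-dodec-11-en-1-yn-4-ol F4.
- Mo(CO)6 and Et3N under irradiation (alkynol cycloisomerisation) give (S)-2-(oct-7-en-1-yl)-2,3-dihydrofuran F5.
- t-BuLi lithiates the enol ether carbon, and alkylation with (S)-tert-butyl[(4-iodobutan-2-yl)oxy]dimethylsilane F6 (from (S)-butane-1,3-diol) gives the silyl ether F7. Bu4NF frees the alcohol F8.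
- Dimethyldioxirane at −78 °C oxidises the enol ether, far faster than the terminal alkene, anti to the octenyl group to give oxirane F9. Added methanol lets the side-chain hydroxyl open it at C5' with inversion, giving the 4-hydroxy spiroketal F10 with the (5S) configuration.
- Xanthate F11 (NaH, CS2, MeI) and Bu3SnH with AIBN (Barton–McCombie deoxygenation) remove the extra hydroxyl and return the route at 8.

Step 11. The risk is slow acylation at the hindered amide, which would allow proton transfer from 17 to the dianion (loss of C3 purity, recovered starting materials) or reaction at the internal carbon or at oxygen. The fallback sets out from 17 and replaces acylation by addition and oxidation. iBu2AlH in THF at −78 °C reduces 17 to the aldehyde F12. The dianion of 19 adds to it at −78 °C to give the β-hydroxy ketone F13 as both carbinol epimers. Dess–Martin periodinane buffered with NaHCO3 oxidises F13 and returns the route at 20.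

Step 2. The risk is incomplete or misdirected second metalation in the presence of the lithium alkoxide (proton shuffling, double alkylation at one carbon) and slow opening of the second oxirane. The fallback sets out from 4 and 2 and uses an alkyne as the linchpin in place of the hydrazone. Propargylmagnesium bromide opens 4 to (S)-hex-5-yn-2-ol F14. Its dianion (n-BuLi, 2 equiv) with BF3·OEt2 opens 2 to the alkynediol F15. Catalytic AuCl in CH2Cl2 then adds both hydroxyls to the same alkyne carbon (5-exo addition, then ketalisation) and returns the route at 8 after the same separation of C5' epimers.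

Step 13. The risk is desilylation without ring closure, because the phenoxide formed first under basic fluoride conditions pushes electron density into the dioxinone carbonyl para to it. The fallback sets out from 22 and changes the order of events. MeI and K2CO3 first convert 22 into the methyl ether F16, which cannot form a phenoxide. Bu4NF then gives the 7-hydroxy-5-methoxyphthalide F17 by the same desilylation and acyl transfer. A second methylation under the conditions of step 14 returns the route at 25.

## Further compounds

F1 | step 12 | (8S)-8-[(tert-butyldimethylsilyl)oxy]-14-(Sk)tetradec-1-ene-1,3,5,7-tetraone (acylketene) | O=C=CC(=O)CC(=O)CC(=O)[C@H](CCCCCC[C@H]1CC[C@]2(CC[C@H](C)O2)O1)O[Si](C)(C)C(C)(C)C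
F2 | step 12 | methyl (8S)-8-[(tert-butyldimethylsilyl)oxy]-3,5,7-trioxo-14-(Sk)tetradecanoate | COC(=O)CC(=O)CC(=O)CC(=O)[C@H](CCCCCC[C@H]1CC[C@]2(CC[C@H](C)O2)O1)O[Si](C)(C)C(C)(C)C
F3 | step 12 | methyl 2-[(1S)-1-[(tert-butyldimethylsilyl)oxy]-7-(Sk)heptyl]-4,6-dihydroxybenzoate | COC(=O)c1c(O)cc(O)cc1[C@H](CCCCCC[C@H]1CC[C@]2(CC[C@H](C)O2)O1)O[Si](C)(C)C(C)(C)C
F4 | step 3 | (S)-dodec-11-en-1-yn-4-ol | C=CCCCCCC[C@H](O)CC#C
F5 | step 3 | (S)-2-(oct-7-en-1-yl)-2,3-dihydrofuran | C=CCCCCCC[C@H]1CC=CO1
F6 | step 3 | (S)-tert-butyl[(4-iodobutan-2-yl)oxy]dimethylsilane | ICC[C@H](C)O[Si](C)(C)C(C)(C)C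
F7 | step 3 | tert-butyldimethyl{[(2S)-4-[(5S)-5-(oct-7-en-1-yl)-4,5-dihydrofuran-2-yl]butan-2-yl]oxy}silane | C=CCCCCCC[C@H]1CC=C(CC[C@H](C)O[Si](C)(C)C(C)(C)C)O1
F8 | step 3 | (2S)-4-[(5S)-5-(oct-7-en-1-yl)-4,5-dihydrofuran-2-yl]butan-2-ol | C=CCCCCCC[C@H]1CC=C(CC[C@H](C)O)O1
F9 | step 3 | oxirane of F8 on the ring face anti to the octenyl group (2,6-dioxabicyclo[3.1.0]hexane) | C=CCCCCCC[C@H]1C[C@@H]2O[C@]2(CC[C@H](C)O)O1
F10 | step 3 | (2S,4S,5S,7S)-7-methyl-2-(oct-7-en-1-yl)-1,6-dioxaspiro[4.4]nonan-4-ol | C=CCCCCCC[C@H]1C[C@H](O)[C@]2(CC[C@H](C)O2)O1
F11 | step 3 | O-[(2S,4S,5S,7S)-7-methyl-2-(oct-7-en-1-yl)-1,6-dioxaspiro[4.4]nonan-4-yl] S-methyl carbonodithioate | C=CCCCCCC[C@H]1C[C@H](OC(=S)SC)[C@]2(CC[C@H](C)O2)O1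
F12 | step 11 | (2S)-2-[(tert-butyldimethylsilyl)oxy]-8-(Sk)octanal | O=C[C@@H](O[Si](C)(C)C(C)(C)C)CCCCCC[C@H]1CC[C@]2(CC[C@H](C)O2)O1
F13 | step 11 | 6-[(5S)-5-[(tert-butyldimethylsilyl)oxy]-4-hydroxy-2-oxo-11-(Sk)undecyl]-2,2-dimethyl-4H-1,3-dioxin-4-one (both C4 epimers) | CC1(C)OC(=O)C=C(CC(=O)CC(O)[C@H](CCCCCC[C@H]2CC[C@]3(CC[C@H](C)O3)O2)O[Si](C)(C)C(C)(C)C)O1
F14 | step 2 | (S)-hex-5-yn-2-ol | C#CCC[C@H](C)O
F15 | step 2 | (2S,8S)-hexadec-15-en-5-yne-2,8-diol | C=CCCCCCC[C@H](O)CC#CCC[C@H](C)O
F16 | step 13 | 5-[(1S)-1-[(tert-butyldimethylsilyl)oxy]-7-(Sk)heptyl]-7-methoxy-2,2-dimethyl-4H-1,3-benzodioxin-4-one | CC1(C)OC(=O)c2c(O1)cc(OC)cc2[C@H](CCCCCC[C@H]3CC[C@]4(CC[C@H](C)O4)O3)O[Si](C)(C)C(C)(C)C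
F17 | step 13 | (3S)-7-hydroxy-5-methoxy-3-[6-(Sk)hexyl]-2-benzofuran-1(3H)-one | COc1cc(O)c2c(c1)[C@H](CCCCCC[C@H]1CC[C@]3(CC[C@H](C)O3)O1)OC2=O
A1 | alternative 1 | alkenyl spiroketal phthalide with an E-alkene next to C2' | COc1cc(OC)c2c(c1)[C@H](CCCC/C=C/[C@H]1CC[C@]3(CC[C@H](C)O3)O1)OC2=O
A2 | alternative 1 | hydroxy keto E-allylic alcohol with an (S) allylic carbinol | COc1cc(OC)c2c(c1)[C@H](CCCC[C@H](O)/C=C/CCC(=O)CC[C@H](C)O)OC2=O
A3 | alternative 2 | 2-[(1S)-1-hydroxy-7-(Sk)heptyl]-4,6-dimethoxy-N,N-diisopropylbenzamide | COc1cc(OC)c(C(=O)N(C(C)C)C(C)C)c(c1)[C@H](CCCCCC[C@H]2CC[C@]3(CC[C@H](C)O3)O2)O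
A4 | alternative 2 | 7-(Sk)heptyl N,N-diisopropylcarbamate | CC(C)N(C(C)C)C(=O)OCCCCCCC[C@H]1CC[C@]2(CC[C@H](C)O2)O1
A5 | alternative 2 | 1-fluoro-3,5-dimethoxybenzene | COc1cc(F)cc(OC)c1
A6 | alternative 2 | 3,5-dimethoxybenzyne | COC1=CC(OC)=CC#C1
A7 | alternative 3 | 4'-hydroxy spiroketal phthalide with the configuration of 25 at C2', C5' and C7' | COc1cc(OC)c2c(c1)[C@H](CCCCCC[C@H]1C[C@H](O)[C@]3(CC[C@H](C)O3)O1)OC2=O
A8 | alternative 3 | ring A 4',5'-enol ether with a free C7' hydroxyl | COc1cc(OC)c2c(c1)[C@H](CCCCCC[C@H]1CC=C(CC[C@H](C)O)O1)OC2=O
A9 | alternative 3 | 4',5'-oxirane of A8 on the face anti to the C2' chain | COc1cc(OC)c2c(c1)[C@H](CCCCCC[C@H]1C[C@@H]3O[C@]3(CC[C@H](C)O)O1)OC2=O
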